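**Retrosynthetic overview**
- Target ⇐ its 5,7,4'-tri-O-benzyl ether; hydrogenolysis comes last and is neutral, so C2 is not at risk.
- Flavanone ring C (formed last) ⇐ 2',6'-dihydroxy-4'-methoxychalcone by a catalyst-controlled 6-endo oxa-Michael closure, the chalcone isomerase step run on the complete biflavonoid skeleton; this sets 2S.
- That chalcone ⇐ flavone-bearing 4-aryloxybenzaldehyde + 2',6'-dihydroxy-4'-methoxyacetophenone (Claisen–Schmidt).
- Diaryl ether ⇐ 3'-hydroxyflavone + 4-fluorobenzaldehyde (SNAr); this differentiates the two halves without a dialdehyde.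
- Flavone ring C (formed first) ⇐ 2'-hydroxychalcone by oxidative cyclization through the flavanone (chalcone isomerase then flavone synthase in one flask) ⇐ two benzyl-protected commercial pieces.

Assumption: 1, 2, 7 and 9 are bought as catalogue compounds.
Assumption: the sense of induction in step 5 cannot be predicted; the catalyst pseudo-enantiomer that gives the 2S product is meant, as checked by CD (2S gives a positive Cotton effect near 330 nm and a negative one near 290 nm).

**Step 1**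
Reactants: 1 1-[2,4-bis(benzyloxy)-6-hydroxyphenyl]ethan-1-one; 2 4-(benzyloxy)-3-hydroxybenzaldehyde
Product: 4 (E)-1-[2,4-bis(benzyloxy)-6-hydroxyphenyl]-3-[4-(benzyloxy)-3-hydroxyphenyl]prop-2-en-1-one, via aldol adduct 3 (not isolated)
Conditions: KOH (50% aq, excess), EtOH, rt, 36 h; then 1 M HCl
Reagents that add atoms: none
Why: Claisen–Schmidt condensation, in which only the methyl ketone can enolise, the meta-phenoxide of 2 does not deactivate the aldehyde, and E1cB loss of water from aldol 3 gives the conjugated E-enone with no stereocenter left.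

**Step 2**
Reactants: 4 (E)-1-[2,4-bis(benzyloxy)-6-hydroxyphenyl]-3-[4-(benzyloxy)-3-hydroxyphenyl]prop-2-en-1-one
Product: 6 5,7-bis(benzyloxy)-2-[4-(benzyloxy)-3-hydroxyphenyl]-4H-chromen-4-one, via racemic flavanone 5 (not isolated)
Conditions: I2 (10 mol%), DMSO, 130 °C, 3 h
Reagents that add atoms: none
Why: Iodine-catalysed oxidative cyclization of a 2'-hydroxychalcone, in which 6-endo oxa-Michael closure to flavanone 5 is followed by iodine-mediated dehydrogenation at C2–C3 with DMSO as terminal oxidant (the flask counterpart of chalcone isomerase then flavone synthase), so the stereocenter of 5 is erased and the benzyl ethers and free phenol are tolerated.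

**Step 3**
Reactants: 6 5,7-bis(benzyloxy)-2-[4-(benzyloxy)-3-hydroxyphenyl]-4H-chromen-4-one; 7 4-fluorobenzaldehyde
Product: 8 4-{2-(benzyloxy)-5-[5,7-bis(benzyloxy)-4-oxo-4H-chromen-2-yl]phenoxy}benzaldehyde
Conditions: K2CO3 (2 equiv), DMF, 90 °C
Reagents that add atoms: none
Why: SNAr (addition–elimination), since the 3'-OH is the only free phenol of 6 and the fluoride of 7 is activated by the para formyl group; no stereocenter is involved.

**Step 4**
Reactants: 8 4-{2-(benzyloxy)-5-[5,7-bis(benzyloxy)-4-oxo-4H-chromen-2-yl]phenoxy}benzaldehyde; 9 1-(2,6-dihydroxy-4-methoxyphenyl)ethan-1-one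
Product: 11 (E)-3-(4-{2-(benzyloxy)-5-[5,7-bis(benzyloxy)-4-oxo-4H-chromen-2-yl]phenoxy}phenyl)-1-(2,6-dihydroxy-4-methoxyphenyl)prop-2-en-1-one, via aldol adduct 10 (not isolated)
Conditions: KOH (50% aq, 10 equiv), EtOH/THF, 0 °C to rt; poured into ice-cold 1 M HCl (pH 3)
Reagents that add atoms: none
Why: Claisen–Schmidt condensation, in which the aldehyde of 8 cannot enolise, the 2-arylchromone resists hydroxide at rt, and strong base holds the product as its open bis-phenoxide so that cold acidic work-up gives the E-chalcone before it can close.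

**Step 5**
Reactants: 11 (E)-3-(4-{2-(benzyloxy)-5-[5,7-bis(benzyloxy)-4-oxo-4H-chromen-2-yl]phenoxy}phenyl)-1-(2,6-dihydroxy-4-methoxyphenyl)prop-2-en-1-one
Product: 12 (2S)-2-(4-{2-(benzyloxy)-5-[5,7-bis(benzyloxy)-4-oxo-4H-chromen-2-yl]phenoxy}phenyl)-5-hydroxy-7-methoxy-2,3-dihydro-4H-chromen-4-one
Conditions: N-[3,5-bis(trifluoromethyl)phenyl]thiourea of 9-amino-9-deoxy-epi-quinidine or 9-amino-9-deoxy-epi-quinine (10 mol%, whichever leads to the 2S flavanone), CH2Cl2/toluene 1:1, −20 °C; filtered through acid-washed silica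
Reagents that add atoms: none
Why: Proposed new method: a chalcone isomerase-like enantioselective 6-endo-trig oxa-Michael closure in which the quinuclidine nitrogen deprotonates the free, acidic 2'-OH to a tight ion pair while the thiourea binds the carbonyl that the other ortho OH already activates by hydrogen bonding, so C–O bond formation at the β-carbon occurs on one enone face and sets C2 as S; the chalcone is stable in neutral aprotic solvent (no background closure) and the chelated 5-hydroxyflavanone reopens too slowly to erode the ee; the closest known reaction is the bifunctional cinchona–thiourea-catalysed asymmetric oxa-Michael cyclization of 2'-hydroxychalcones and their α-alkoxycarbonyl derivatives to flavanones.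

**Step 6**
Reactants: 12 (2S)-2-(4-{2-(benzyloxy)-5-[5,7-bis(benzyloxy)-4-oxo-4H-chromen-2-yl]phenoxy}phenyl)-5-hydroxy-7-methoxy-2,3-dihydro-4H-chromen-4-one
Product: 13 (2S)-2-{4-[5-(5,7-dihydroxy-4-oxo-4H-chromen-2-yl)-2-hydroxyphenoxy]phenyl}-5-hydroxy-7-methoxy-2,3-dihydro-4H-chromen-4-one
Conditions: H2 (1 atm), 10% Pd/C, THF/MeOH 1:1, rt, stopped at full conversion
Reagents that add atoms: none
Why: Hydrogenolysis of three aryl benzyl ethers over Pd/C under neutral conditions, which leaves the aryl methyl ether, the diaryl ether, both pyranone carbonyls and the flavone C2=C3 bond intact and cannot epimerise C2, so the 2S center from step 5 is carried into the target.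

**Compound list**
1 | 1-[2,4-bis(benzyloxy)-6-hydroxyphenyl]ethan-1-one | CC(=O)c1c(O)cc(OCc2ccccc2)cc1OCc1ccccc1 | starting material
2 | 4-(benzyloxy)-3-hydroxybenzaldehyde | O=Cc1ccc(OCc2ccccc2)c(O)c1 | starting material
3 | 1-[2,4-bis(benzyloxy)-6-hydroxyphenyl]-3-[4-(benzyloxy)-3-hydroxyphenyl]-3-hydroxypropan-1-one (racemic aldol adduct; not isolated) | O=C(CC(O)c1ccc(OCc2ccccc2)c(O)c1)c1c(O)cc(OCc2ccccc2)cc1OCc1ccccc1 | intermediate
4 | (E)-1-[2,4-bis(benzyloxy)-6-hydroxyphenyl]-3-[4-(benzyloxy)-3-hydroxyphenyl]prop-2-en-1-one | O=C(/C=C/c1ccc(OCc2ccccc2)c(O)c1)c1c(O)cc(OCc2ccccc2)cc1OCc1ccccc1 | intermediate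
5 | 5,7-bis(benzyloxy)-2-[4-(benzyloxy)-3-hydroxyphenyl]-2,3-dihydro-4H-chromen-4-one (racemic flavanone; not isolated) | O=C1CC(c2ccc(OCc3ccccc3)c(O)c2)Oc2cc(OCc3ccccc3)cc(OCc3ccccc3)c21 | intermediate
6 | 5,7-bis(benzyloxy)-2-[4-(benzyloxy)-3-hydroxyphenyl]-4H-chromen-4-one (5,7,4'-tri-O-benzylluteolin) | O=c1cc(-c2ccc(OCc3ccccc3)c(O)c2)oc2cc(OCc3ccccc3)cc(OCc3ccccc3)c12 | intermediate
7 | 4-fluorobenzaldehyde | O=Cc1ccc(F)cc1 | starting material
8 | 4-{2-(benzyloxy)-5-[5,7-bis(benzyloxy)-4-oxo-4H-chromen-2-yl]phenoxy}benzaldehyde | O=Cc1ccc(Oc2cc(-c3cc(=O)c4c(OCc5ccccc5)cc(OCc5ccccc5)cc4o3)ccc2OCc2ccccc2)cc1 | intermediate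
9 | 1-(2,6-dihydroxy-4-methoxyphenyl)ethan-1-one | CC(=O)c1c(O)cc(OC)cc1O | starting material
10 | 3-(4-{2-(benzyloxy)-5-[5,7-bis(benzyloxy)-4-oxo-4H-chromen-2-yl]phenoxy}phenyl)-1-(2,6-dihydroxy-4-methoxyphenyl)-3-hydroxypropan-1-one (racemic aldol adduct; not isolated) | COc1cc(O)c(C(=O)CC(O)c2ccc(Oc3cc(-c4cc(=O)c5c(OCc6ccccc6)cc(OCc6ccccc6)cc5o4)ccc3OCc3ccccc3)cc2)c(O)c1 | intermediate
11 | (E)-3-(4-{2-(benzyloxy)-5-[5,7-bis(benzyloxy)-4-oxo-4H-chromen-2-yl]phenoxy}phenyl)-1-(2,6-dihydroxy-4-methoxyphenyl)prop-2-en-1-one | COc1cc(O)c(C(=O)/C=C/c2ccc(Oc3cc(-c4cc(=O)c5c(OCc6ccccc6)cc(OCc6ccccc6)cc5o4)ccc3OCc3ccccc3)cc2)c(O)c1 | intermediate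
12 | (2S)-2-(4-{2-(benzyloxy)-5-[5,7-bis(benzyloxy)-4-oxo-4H-chromen-2-yl]phenoxy}phenyl)-5-hydroxy-7-methoxy-2,3-dihydro-4H-chromen-4-one | COc1cc(O)c2c(c1)O[C@H](c1ccc(Oc3cc(-c4cc(=O)c5c(OCc6ccccc6)cc(OCc6ccccc6)cc5o4)ccc3OCc3ccccc3)cc1)CC2=O | intermediate
13 | (2S)-2-{4-[5-(5,7-dihydroxy-4-oxo-4H-chromen-2-yl)-2-hydroxyphenoxy]phenyl}-5-hydroxy-7-methoxy-2,3-dihydro-4H-chromen-4-one | COc1cc(O)c2c(c1)O[C@H](c1ccc(Oc3cc(-c4cc(=O)c5c(O)cc(O)cc5o4)ccc3O)cc1)CC2=O | target

**Totals**
Total step count: 6. Longest linear sequence: 6 steps (1 or 2 to 13); the route is fully linear, with 7 and 9 entering as bought pieces.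

**Steps most likely to fail**

Step 5 is the riskiest. The catalyst class has not been shown on a 2',6'-dihydroxychalcone of this size, so the ee may be moderate. The fallback sets out from 11 and comes back at 12. 11 is closed without stereocontrol (NaOAc, EtOH/THF, reflux) to the racemic tri-O-benzyl flavanone F1. Its enantiomers are separated by preparative SFC on an amylose tris(3,5-dimethylphenylcarbamate) phase. The 2S enantiomer is 12; the 2R enantiomer is racemised through the chalcone (NaOAc, EtOH, reflux) and separated again.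

Step 4 is second. The doubly deprotonated ketone 9 is a sluggish enolate precursor, hydroxide may attack the chromone, and the chalcone can close to racemic flavanone on work-up. The fallback sets out from 9 and comes back at 11. 9 is mono-protected (MOMCl 1.05 equiv, iPr2NEt, CH2Cl2, 0 °C) to 1-[2-hydroxy-4-methoxy-6-(methoxymethoxy)phenyl]ethan-1-one F2. F2 carries a single phenoxide and condenses with 8 under milder base (Ba(OH)2·8H2O, MeOH/THF, 40 °C) to the slow-closing mono-MOM chalcone (E)-3-(4-{2-(benzyloxy)-5-[5,7-bis(benzyloxy)-4-oxo-4H-chromen-2-yl]phenoxy}phenyl)-1-[2-hydroxy-4-methoxy-6-(methoxymethoxy)phenyl]prop-2-en-1-one F3. Its MOM ether, ortho to the chelating ketone, is removed with 2 M HCl in MeOH/THF at rt, stopped before any flavanone forms, which gives 11.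

Step 6 is third. The flavone C2=C3 bond or the benzylic C2–O bond of the flavanone may be reduced, and the poorly soluble substrate may debenzylate incompletely. The fallback sets out from 11 and comes back at 13, with deprotection and ring closure exchanged. BCl3 (6 equiv) with pentamethylbenzene in CH2Cl2 at −78 °C removes the three benzyl groups without touching the enone or the non-chelated methyl ether. This gives the free chalcone (E)-3-{4-[5-(5,7-dihydroxy-4-oxo-4H-chromen-2-yl)-2-hydroxyphenoxy]phenyl}-1-(2,6-dihydroxy-4-methoxyphenyl)prop-2-en-1-one F4. F4 is then closed enantioselectively as the last operation, giving 13 with no reduction step. The closure uses recombinant chalcone isomerase in pH 7.5 phosphate buffer/DMSO, which gives 2S flavanones from 2',6'-dihydroxychalcones, or the thiourea of step 5, as the pseudo-enantiomer giving 13.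

**Further compounds**
F1 | step 5 | racemic 2-(4-{2-(benzyloxy)-5-[5,7-bis(benzyloxy)-4-oxo-4H-chromen-2-yl]phenoxy}phenyl)-5-hydroxy-7-methoxy-2,3-dihydro-4H-chromen-4-one | COc1cc(O)c2c(c1)OC(c1ccc(Oc3cc(-c4cc(=O)c5c(OCc6ccccc6)cc(OCc6ccccc6)cc5o4)ccc3OCc3ccccc3)cc1)CC2=O
F2 | step 4 | 1-[2-hydroxy-4-methoxy-6-(methoxymethoxy)phenyl]ethan-1-one | CC(=O)c1c(O)cc(OC)cc1OCOC
F3 | step 4 | (E)-3-(4-{2-(benzyloxy)-5-[5,7-bis(benzyloxy)-4-oxo-4H-chromen-2-yl]phenoxy}phenyl)-1-[2-hydroxy-4-methoxy-6-(methoxymethoxy)phenyl]prop-2-en-1-one | COCOc1cc(OC)cc(O)c1C(=O)/C=C/c1ccc(Oc2cc(-c3cc(=O)c4c(OCc5ccccc5)cc(OCc5ccccc5)cc4o3)ccc2OCc2ccccc2)cc1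
F4 | step 6 | (E)-3-{4-[5-(5,7-dihydroxy-4-oxo-4H-chromen-2-yl)-2-hydroxyphenoxy]phenyl}-1-(2,6-dihydroxy-4-methoxyphenyl)prop-2-en-1-one | COc1cc(O)c(C(=O)/C=C/c2ccc(Oc3cc(-c4cc(=O)c5c(O)cc(O)cc5o4)ccc3O)cc2)c(O)c1
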